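The route rests on cutting the C9–C11 bond between the vinylic carbon C9 of ring B and the ethano bridge. In one flask, 9-BBN hydroborates only the vinyl group (C11=C12) of a 3-vinyl-5,6-dihydro-2H-pyran, and palladium then joins the primary borane to the C9 enol triflate of an 11-nordrimane. The step exploits two features. C9 lies beside the quaternary C10, so the nor-ketone enolate can only be C8=C9 and the triflate fixes the tetrasubstituted alkene. The dihydropyran ring ties O-C24 to O-C16, locks the C13=C14 geometry and masks both hydroxyls. The furan becomes the butenolide afterwards.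

Key step: step 8

Remark: terpenoid numbering is used (ring A C1–C5 and C10, ring B C5–C10, gem-dimethyl on C4, methyl groups on C8 and C10, bridge C11–C12, alkene C13=C14, C15H2, carbinol C16, butenolide C17–C19 and C25, hydroxymethyl C24). The acetal and hemiacetal carbons C24 and C25 are carried as epimer mixtures because both end as CH2.

Step 1
Reactants: 1 (+)-sclareolide
Product: 5 9(11)-dehydrosclareolide, via lactone lithium enolate 2 (not isolated), via 11α-phenylselanyl lactone 3 (not isolated), via selenoxide 4 (not isolated)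
Conditions: LiN(iPr)2, THF, −78 °C; PhSeCl, −78 °C; then 30% aq. H2O2, 0 °C to rt
Reagents that add atoms: PhSeCl, Cl[Se]c1ccccc1 (selenium and phenyl are carried only in 3 and 4); H2O2, OO (its oxygen is carried only in 4)
Why: Enolate selenenylation and selenoxide syn-elimination: PhSeCl should approach C11 of enolate 2 from the α face, away from the axial methyl groups on C8 and C10, which puts selenium cis to H-9, the only β-hydrogen, so that 4 can eliminate only to the C9=C11 butenolide while C5, C8 and C10 stay untouched.

Step 2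
Reactants: 5 9(11)-dehydrosclareolide
Product: 8 8α-hydroxy-11-nordriman-9-one, via secondary ozonide 6 (not isolated), via keto glyoxylate 7 (not isolated)
Conditions: O3, CH2Cl2, −78 °C; PPh3, −78 °C to rt; then K2CO3 (cat.), MeOH, 0 °C
Reagents that add atoms: ozone, [O-][O+]=O
Why: Ozonolysis (Criegee mechanism) cleaves the only alkene, turns C9 into the ketone and leaves C11–C12 as a glyoxylate on O-8, an activated ester that base-catalysed transesterification with methanol removes under conditions too mild for an α-ketol shift.

Step 3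
Reactants: 8 8α-hydroxy-11-nordriman-9-one
Product: 9 exocyclic enone (4aS,8aS)-5,5,8a-trimethyl-2-methylideneoctahydronaphthalen-1(2H)-one
Conditions: SOCl2, pyridine, CH2Cl2, −20 to 0 °C
Reagents that add atoms: none
Why: Dehydration by E2 elimination of the chlorosulfite: the equatorial C8–O bond finds antiperiplanar hydrogens only in the C8 methyl group and C9 bears none, so the exocyclic enone should form.

Step 4
Reactants: 9 exocyclic enone
Product: 11 C9 enol triflate of the 11-nordrimane, via lithium enolate 10 (not isolated)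
Conditions: LiBH(s-Bu)3, THF, −78 °C; then Comins reagent, −78 to 0 °C
Reagents that add atoms: Comins reagent, O=S(=O)(N(c1ccc(Cl)cn1)S(=O)(=O)C(F)(F)F)C(F)(F)F
Why: Conjugate reduction with enolate trapping: the bulky borohydride adds hydride 1,4 to the fixed s-cis enone, whose carbonyl is screened by C10, the exocyclic CH2 becomes the C8 methyl group, and O-sulfonylation of the only possible enolate gives the tetrasubstituted C8=C9 enol triflate.

Step 5
Reactants: 12 furan-3-carbaldehyde; 13 allyltributylstannane
Product: 15 (R)-1-(furan-3-yl)but-3-en-1-ol, via tributylstannyl ether 14 (not isolated)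
Conditions: (R)-BINOL (20 mol %), Ti(OiPr)4 (10 mol %), 4 Å MS, CH2Cl2, −20 °C; aq. NaHCO3
Reagents that add atoms: none
Why: Keck asymmetric allylation: the (R)-BINOL titanium Lewis acid binds the aldehyde and exposes the face whose attack by the allylstannane gives the (R)-carbinol, the future C16.

Step 6
Reactants: 15 (R)-1-(furan-3-yl)but-3-en-1-ol; 16 3,3-diethoxyprop-1-yne
Product: 17 mixed propynal acetal (enyne, both C24 epimers)
Conditions: PPTS (cat.), 16 in excess, toluene, 50 °C, EtOH removed under reduced pressure
Reagents that add atoms: none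
Why: Acid-catalysed transacetalisation, driven by excess 16 and removal of ethanol, exchanges one ethoxy group without breaking the C16–O bond, so that C16 keeps its configuration and the new acetal centre C24 needs no control.

Step 7
Reactants: 17 mixed propynal acetal
Product: 18 (6R)-2-ethoxy-3-ethenyl-6-(furan-3-yl)-5,6-dihydro-2H-pyran (both C24 epimers)
Conditions: second-generation Grubbs catalyst (5 mol %), ethylene (1 atm), CH2Cl2, 40 °C
Reagents that add atoms: none
Why: Ring-closing enyne metathesis in the exo mode closes the six-membered ring between C13 and C14, which forces C24 and C15 cis on the new alkene, and moves the terminal methylene onto the former alkyne terminus to give the C11=C12 vinyl group, with ethylene keeping the ruthenium carbene active.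

Step 8
Reactants: 18 3-vinyl dihydropyran acetal; 11 C9 enol triflate
Product: 20 coupled furyl dihydropyran acetal, via B-alkyl-9-BBN 19 (not isolated)
Conditions: 18, 9-BBN-H, THF, 0 °C to rt; then 11, PdCl2(dppf) (10 mol %), AsPh3, Cs2CO3, DMF/THF/H2O, 50 °C
Reagents that add atoms: 9-BBN-H, B1C2CCCC1CCC2 (boron and its bicycle are carried only in 19; only hydrogen stays in 20)
Why: 9-BBN-H adds in a four-centre, anti-Markovnikov fashion to the monosubstituted C11=C12 bond of 18 and places boron on C11 to give 19; zerovalent palladium inserts into the C9–O bond of 11, the base-activated borate hands the primary C11 over to divalent palladium, and reductive elimination forms C9–C11 with the alkene held at C8=C9. The closest known reaction type is the B-alkyl Suzuki–Miyaura coupling of enol triflates with 9-BBN adducts of terminal alkenes, run as hydroboration and coupling in one flask. No ring is closed and no stereocentre is created, and C5, C10 and C16 are spectators, so both acetal epimers of 18 can be used. The hydroboration must choose among four π systems, and sterics secure this: the bulky borane takes the only monosubstituted alkene and leaves the trisubstituted ring alkene C13=C14 and the aromatic furan. The position of the tetrasubstituted alkene is secured by the substrate, since the triflate sits on the only enol position that the quaternary C10 allows. The crowding at C9 (quaternary C10, methyl on C8) slows transmetalation, which is why a wide-bite-angle ligand, AsPh3 as co-ligand and a primary unbranched borane are chosen so that coupling outruns β-hydride elimination.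

Step 9
Reactants: 20 coupled furyl dihydropyran acetal
Product: 22 γ-hydroxybutenolide acetal, via furan endoperoxide 21 (not isolated)
Conditions: O2, tetraphenylporphyrin (cat.), visible light, iPr2NEt, CH2Cl2, −78 °C
Reagents that add atoms: oxygen, O=O
Why: [4+2] Cycloaddition of singlet oxygen to the furan and Kornblum–DeLaMare fragmentation of endoperoxide 21: the hindered amine removes the endoperoxide proton remote from C16, which puts the carbonyl at C19 and the hydroxyl at C25, and at −78 °C the electron-rich furan should react ahead of the crowded C8=C9 and the acetal-deactivated C13=C14 alkenes.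

Step 10
Reactants: 22 γ-hydroxybutenolide acetal
Product: 23 bis-hemiacetal (C24 lactol and C25 hydroxybutenolide)
Conditions: AcOH, THF, H2O, 35 °C
Reagents that add atoms: water, O
Why: Acid-catalysed acetal hydrolysis through the allyl-stabilised oxocarbenium ion at C24 frees the lactol under conditions that the hydroxybutenolide, the tetrasubstituted alkene and the C16–O bond (next to an electron-poor alkene) should tolerate.

Step 11
Reactants: 23 bis-hemiacetal
Product: 25 CNP0224983.2 (target), via sodium hydroxy carboxylate 24 (not isolated)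
Conditions: NaBH4, EtOH, 0 °C; then 1 M HCl
Reagents that add atoms: NaBH4, [Na+].[BH4-] (sodium is carried only in 24; only hydrogen stays in 25)
Why: Borohydride reduction of the aldehyde ring-chain tautomers of both hemiacetals funnels all C24 and C25 epimers into one triol carboxylate with 1,2-selectivity at the enal and with the ring-derived alkene geometry kept, and acidification lactonises only the C25 hydroxyl, the one cis to the carboxyl group, to the butenolide.

Compound list
1 | (+)-sclareolide, (3aR,5aS,9aS,9bR)-3a,6,6,9a-tetramethyldecahydronaphtho[2,1-b]furan-2(1H)-one | C[C@]12CCCC([C@@H]1CC[C@@]3([C@@H]2CC(=O)O3)C)(C)C | starting material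
2 | lithium enolate of 1 (C11=C12) | C[C@]12CCCC([C@@H]1CC[C@@]3([C@@H]2C=C([O-])O3)C)(C)C.[Li+] | intermediate
3 | 11α-(phenylselanyl)sclareolide (SePh cis to H-9) | C[C@]12CCCC([C@@H]1CC[C@@]3([C@@H]2[C@H]([Se]c4ccccc4)C(=O)O3)C)(C)C | intermediate
4 | selenoxide of 3 (selenium centre undefined) | C[C@]12CCCC([C@@H]1CC[C@@]3([C@@H]2[C@H]([Se](=O)c4ccccc4)C(=O)O3)C)(C)C | intermediate
5 | 9(11)-dehydrosclareolide, (3aR,5aS,9aS)-butenolide with the C9=C11 double bond | C[C@]12CCCC([C@@H]1CC[C@@]3(C2=CC(=O)O3)C)(C)C | intermediate
6 | secondary ozonide of 5 (1,2,4-trioxolane across C9 and C11, new centres undefined) | C[C@]12CCCC([C@@H]1CC[C@@]3(C24OOC(O4)C(=O)O3)C)(C)C | intermediate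
7 | 9-oxo-11-nordriman-8α-yl glyoxylate | C[C@]12CCCC([C@@H]1CC[C@@](OC(=O)C=O)(C2=O)C)(C)C | intermediate
8 | 8α-hydroxy-11-nordriman-9-one, (2R,4aS,8aS)-2-hydroxy-2,5,5,8a-tetramethyloctahydronaphthalen-1(2H)-one | C[C@]12CCCC([C@@H]1CC[C@@](O)(C2=O)C)(C)C | intermediate
9 | (4aS,8aS)-5,5,8a-trimethyl-2-methylideneoctahydronaphthalen-1(2H)-one | C=C1C(=O)[C@@]2(C)CCCC(C)(C)[C@@H]2CC1 | intermediate
10 | lithium (4aS,8aS)-2,5,5,8a-tetramethyl-3,4,4a,5,6,7,8,8a-octahydronaphthalen-1-olate | CC1=C([O-])[C@@]2(C)CCCC(C)(C)[C@@H]2CC1.[Li+] | intermediate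
11 | (4aS,8aS)-2,5,5,8a-tetramethyl-3,4,4a,5,6,7,8,8a-octahydronaphthalen-1-yl trifluoromethanesulfonate | CC1=C(OS(=O)(=O)C(F)(F)F)[C@@]2(C)CCCC(C)(C)[C@@H]2CC1 | intermediate
12 | furan-3-carbaldehyde | O=Cc1ccoc1 | starting material
13 | allyltributylstannane | C=CC[Sn](CCCC)(CCCC)CCCC | starting material
14 | tributylstannyl ether of 15 | C=CC[C@@H](O[Sn](CCCC)(CCCC)CCCC)c1ccoc1 | intermediate
15 | (R)-1-(furan-3-yl)but-3-en-1-ol | C=CC[C@@H](O)c1ccoc1 | intermediate
16 | 3,3-diethoxyprop-1-yne | C#CC(OCC)OCC | starting material
17 | 3-[(1R)-1-(1-ethoxyprop-2-yn-1-yloxy)but-3-en-1-yl]furan (both acetal epimers) | C=CC[C@@H](OC(OCC)C#C)c1ccoc1 | intermediate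
18 | (6R)-2-ethoxy-3-ethenyl-6-(furan-3-yl)-5,6-dihydro-2H-pyran (both C2 epimers) | C=CC1=CC[C@@H](OC1OCC)c2ccoc2 | intermediate
19 | 9-{2-[(6R)-2-ethoxy-6-(furan-3-yl)-5,6-dihydro-2H-pyran-3-yl]ethyl}-9-borabicyclo[3.3.1]nonane | C(CB1C2CCCC1CCC2)C3=CC[C@@H](OC3OCC)c4ccoc4 | intermediate
20 | (6R)-2-ethoxy-6-(furan-3-yl)-3-{2-[(4aS,8aS)-2,5,5,8a-tetramethyl-3,4,4a,5,6,7,8,8a-octahydronaphthalen-1-yl]ethyl}-5,6-dihydro-2H-pyran | CC1=C(CCC3=CC[C@@H](OC3OCC)c4ccoc4)[C@@]2(C)CCCC(C)(C)[C@@H]2CC1 | intermediate
21 | furan endoperoxide of 20 (2,3,7-trioxabicyclo[2.2.1]hept-5-ene, new centres undefined) | CC1=C(CCC3=CC[C@@H](OC3OCC)C4=CC5OOC4O5)[C@@]2(C)CCCC(C)(C)[C@@H]2CC1 | intermediate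
22 | 5-hydroxy-4-[(6R)-dihydropyranyl]furan-2(5H)-one derived from 20 (ethyl acetal kept, C24 and C25 epimers) | CC1=C(CCC3=CC[C@@H](OC3OCC)C4=CC(=O)OC4O)[C@@]2(C)CCCC(C)(C)[C@@H]2CC1 | intermediate
23 | bis-hemiacetal: C24 lactol and C25 hydroxybutenolide (all epimers) | CC1=C(CCC3=CC[C@@H](OC3O)C4=CC(=O)OC4O)[C@@]2(C)CCCC(C)(C)[C@@H]2CC1 | intermediate
24 | sodium salt of the open triol acid (C25 hydroxymethyl cis to the carboxylate) | CC1=C(CC/C(=C/C[C@@H](O)/C(CO)=C/C(=O)[O-])CO)[C@@]2(C)CCCC(C)(C)[C@@H]2CC1.[Na+] | intermediate
25 | CNP0224983.2, 4-{(1R,3Z)-1-hydroxy-4-(hydroxymethyl)-6-[(4aS,8aS)-2,5,5,8a-tetramethyl-3,4,4a,5,6,7,8,8a-octahydronaphthalen-1-yl]hex-3-en-1-yl}furan-2(5H)-one | CC1=C(CC/C(=C/C[C@@H](O)C2=CC(=O)OC2)CO)[C@@]2(C)CCCC(C)(C)[C@@H]2CC1 | target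

Total step count: 11. Longest linear sequence: 8 steps (steps 1–4 and 8–11).

Steps most likely to fail

**Step 8.** Transmetalation at the crowded alkenylpalladium may be so slow that β-hydride elimination, protodeboronation and hydrolysis of the triflate overtake the coupling. The fallback is a Zweifel olefination, which forms the bond by a 1,2-metallate shift and needs no metal catalyst in the bond-forming event. It sets out from 11 and 19 and comes back at 20.
- Miyaura borylation of 11 (B2pin2, PdCl2(dppf), KOAc, dioxane) would give the alkenyl pinacol boronate F1.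
- Borane 19, made from 18 as before, would be turned with I2 and NaOMe into the primary iodide F2, and t-BuLi at −78 °C would convert this into the alkyllithium F3.
- Addition of F3 to F1 would form the lithium boronate complex F4.
- I2 would trigger migration of C11 from boron to C9 to give the β-iodo boronic ester F5, and NaOMe would eliminate boron and iodine to give 20.

**Step 9.** Chemoselectivity may be lost if the ene reaction of singlet oxygen at the tetrasubstituted C8=C9 alkene competes with cycloaddition to the furan. The fallback oxidises the furan before the union, when no electron-rich alkene is present. It sets out from 17 and comes back at 25.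
- Photooxygenation of 17 under the same conditions would give the hydroxybutenolide enyne F6, and NaBH4 followed by acid would give the butenolide enyne F7.
- Ring-closing enyne metathesis would give the butenolide diene F8, and 9-BBN-H would give its borane F9.
- Coupling of F9 with 11 (PdCl2(dppf), Cs2CO3) would give the butenolide acetal F10.
- Aqueous acid would give the lactol F11, and NaBH4 would reduce this to 25.

**Step 6.** The furyl carbinol may ionise at C16–O under acid, with erosion of configuration and ether formation, while exchange at the alkynyl acetal stays sluggish. The fallback replaces the acid equilibrium by an irreversible O-alkylation under base. It sets out from 16 and 15 and comes back at 17.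
- Acetal 16 with acetyl chloride and catalytic ZnCl2 would give 3-chloro-3-ethoxyprop-1-yne F12.
- F12 would alkylate alcohol 15 in the presence of iPr2NEt in CH2Cl2 at 0 °C to give 17.

Further compounds
F1 | step 8 | 4,4,5,5-tetramethyl-2-[(4aS,8aS)-2,5,5,8a-tetramethyl-3,4,4a,5,6,7,8,8a-octahydronaphthalen-1-yl]-1,3,2-dioxaborolane | CC1=C(B3OC(C)(C)C(C)(C)O3)[C@@]2(C)CCCC(C)(C)[C@@H]2CC1
F2 | step 8 | (6R)-2-ethoxy-6-(furan-3-yl)-3-(2-iodoethyl)-5,6-dihydro-2H-pyran | ICCC1=CC[C@@H](OC1OCC)c2ccoc2
F3 | step 8 | alkyllithium from F2 | [Li]CCC1=CC[C@@H](OC1OCC)c2ccoc2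
F4 | step 8 | lithium boronate complex of F1 and F3 | CC1=C([B-]3(CCC4=CC[C@@H](OC4OCC)c5ccoc5)OC(C)(C)C(C)(C)O3)[C@@]2(C)CCCC(C)(C)[C@@H]2CC1.[Li+]
F5 | step 8 | β-iodo boronic ester (iodine on C8, boron and C11 on C9, new centres undefined) | CC1(I)C(CCC3=CC[C@@H](OC3OCC)c4ccoc4)(B5OC(C)(C)C(C)(C)O5)[C@@]2(C)CCCC(C)(C)[C@@H]2CC1
F6 | step 9 | hydroxybutenolide enyne | C=CC[C@@H](OC(OCC)C#C)C1=CC(=O)OC1O
F7 | step 9 | butenolide enyne | C=CC[C@@H](OC(OCC)C#C)C1=CC(=O)OC1
F8 | step 9 | butenolide diene, 4-[(6R)-2-ethoxy-3-ethenyl-5,6-dihydro-2H-pyran-6-yl]furan-2(5H)-one | C=CC1=CC[C@@H](OC1OCC)C2=CC(=O)OC2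
F9 | step 9 | 9-BBN adduct of F8 | C(CB1C2CCCC1CCC2)C3=CC[C@@H](OC3OCC)C4=CC(=O)OC4
F10 | step 9 | coupled butenolide acetal | CC1=C(CCC3=CC[C@@H](OC3OCC)C4=CC(=O)OC4)[C@@]2(C)CCCC(C)(C)[C@@H]2CC1
F11 | step 9 | coupled butenolide lactol | CC1=C(CCC3=CC[C@@H](OC3O)C4=CC(=O)OC4)[C@@]2(C)CCCC(C)(C)[C@@H]2CC1
F12 | step 6 | 3-chloro-3-ethoxyprop-1-yne | C#CC(Cl)OCC
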